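**Plan**

- Retrosynthesis: the eight O‑methyl bonds are cut last. The furan is then cut at its ring C O–C bond and at the ring C–ring D biaryl bond, so ring D returns as an ortho‑oxygenated aryllithium and ring C as a methoxy‑quinone.
- The dioxin is cut at both O–C(ring C) bonds, which gives a ring A–B catechol and 2,3‑dichloro‑5‑methoxy‑1,4‑benzoquinone. The two diaryl ether bonds to rings A and E are cut as copper‑mediated O‑arylations.
- Enabling feature: in ring C the two dioxin carbons are adjacent and sit between the hydroxyl carbon and the biaryl carbon, which are para to each other. This is the pattern of a 2,3‑dihalo‑1,4‑quinone, and the furan‑oxygen carbon of ring C corresponds to its methoxy carbon.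
- Forward: one aryloxyphenol (7) is made once and used twice, as rings A/B and as rings E/D. Formylation and Dakin oxidation give the catechol, the dioxin closes in step 10, ring D is attached in step 12, the furan closes in step 13, ring C is aromatised in step 14, and all methyl ethers are removed in step 15.
- Stereochemistry: the target has no stereocentre. The single carbinol centre formed in step 12 is racemic and is destroyed in step 14.

Key step: step 10

Remark on ring letters: A is the 3,5‑dioxygenated phenoxy ring on the dioxin side, B the outer dioxin ring, C the central ring, D the outer furan ring, E the phenoxy ring on ring D.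

Assumption: chlorination of 5‑chlorovanillin is taken to occur at C6 (para to the methoxy group), as the corresponding bromination of 5‑bromovanillin does.

**Route**

Step 1
Reactants: 1 2-hydroxy-4,6-dimethoxybenzaldehyde
Product: 2 2-(benzyloxy)-4,6-dimethoxybenzaldehyde
Conditions: BnBr, K2CO3, DMF, 60 °C
Reagents that add atoms: benzyl bromide, BrCc1ccccc1
Why: Williamson ether synthesis on the only hydroxyl; it masks the oxygen that later becomes the free phenol of 7.

Step 2
Reactants: 2 2-(benzyloxy)-4,6-dimethoxybenzaldehyde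
Product: 4 2-(benzyloxy)-4,6-dimethoxyphenol, via aryl formate 3 (not isolated)
Conditions: mCPBA, CH2Cl2, 0 °C to rt; NaHCO3 wash; then K2CO3 (cat.), MeOH, rt
Reagents that add atoms: 3-chloroperoxybenzoic acid, OOC(=O)c1cccc(Cl)c1
Why: Baeyer–Villiger (Dakin‑type) oxidation in which the electron‑rich trialkoxyaryl group migrates, followed by methanolysis of the formate; the new hydroxyl is unambiguously the one flanked by OBn and OMe.

Step 3
Reactants: 4 2-(benzyloxy)-4,6-dimethoxyphenol; 5 1-iodo-3,5-dimethoxybenzene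
Product: 6 1-(benzyloxy)-2-(3,5-dimethoxyphenoxy)-3,5-dimethoxybenzene
Conditions: CuI (10 mol %), picolinic acid (20 mol %), K3PO4, DMSO, 90 °C
Reagents that add atoms: none
Why: Ullmann‑type copper‑catalysed O‑arylation; the picolinic acid system is suited to di‑ortho‑substituted, electron‑rich phenols.

Step 4
Reactants: 6 1-(benzyloxy)-2-(3,5-dimethoxyphenoxy)-3,5-dimethoxybenzene
Product: 7 2-(3,5-dimethoxyphenoxy)-3,5-dimethoxyphenol
Conditions: H2 (1 atm), Pd/C (palladium on carbon), EtOAc/MeOH, rt
Reagents that add atoms: none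
Why: catalytic hydrogenolysis of the benzyl ether; aryl methyl ethers and the diaryl ether are inert.

Step 5
Reactants: 7 2-(3,5-dimethoxyphenoxy)-3,5-dimethoxyphenol
Product: 9 3-(3,5-dimethoxyphenoxy)-2-hydroxy-4,6-dimethoxybenzaldehyde, via hydroxymethyl phenol 8 (not isolated)
Conditions: MgCl2, Et3N, paraformaldehyde, MeCN, reflux; then aq. HCl
Reagents that add atoms: paraformaldehyde (as formaldehyde), C=O
Why: Casnati–Skattebøl ortho‑formylation; the magnesium phenoxide delivers formaldehyde to its only free ortho carbon and a second formaldehyde oxidises the benzylic alkoxide by hydride transfer, so the para carbon and ring A stay untouched.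

Step 6
Reactants: 9 3-(3,5-dimethoxyphenoxy)-2-hydroxy-4,6-dimethoxybenzaldehyde
Product: 11 3-(3,5-dimethoxyphenoxy)-4,6-dimethoxybenzene-1,2-diol, via catechol monoformate 10 (not isolated)
Conditions: H2O2 (30 % aq.), B(OH)3, THF, rt, argon; product used at once
Reagents that add atoms: hydrogen peroxide, OO
Why: Dakin oxidation of an ortho‑hydroxybenzaldehyde (aryl migration, then formate hydrolysis); the boric acid variant avoids the basic medium in which the very electron‑rich catechol would autoxidise.

Step 7
Reactants: 12 5-chlorovanillin (3-chloro-4-hydroxy-5-methoxybenzaldehyde)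
Product: 13 5,6-dichlorovanillin (2,3-dichloro-4-hydroxy-5-methoxybenzaldehyde)
Conditions: SO2Cl2, AcOH, rt
Reagents that add atoms: sulfuryl chloride, O=S(=O)(Cl)Cl
Why: electrophilic aromatic chlorination; both positions ortho to the hydroxyl are blocked and the carbon para to the methoxy group is the most activated one left.

Step 8
Reactants: 13 5,6-dichlorovanillin
Product: 15 2,3-dichloro-5-methoxybenzene-1,4-diol, via aryl formate 14 (not isolated)
Conditions: H2O2 (30 % aq.), NaOH (aq.), 0 °C to rt, N2; then aq. HCl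
Reagents that add atoms: hydrogen peroxide, OO
Why: Dakin oxidation of a para‑hydroxybenzaldehyde; the para phenoxide drives aryl migration and the formate is hydrolysed in the alkaline medium.

Step 9
Reactants: 15 2,3-dichloro-5-methoxybenzene-1,4-diol
Product: 16 2,3-dichloro-5-methoxy-1,4-benzoquinone
Conditions: Ag2O, MgSO4, Et2O, rt
Reagents that add atoms: none
Why: mild two‑electron oxidation of a hydroquinone to the quinone under neutral anhydrous conditions that leave the vinylic chlorides and the methoxy group intact.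

Step 10
Reactants: 11 3-(3,5-dimethoxyphenoxy)-4,6-dimethoxybenzene-1,2-diol; 16 2,3-dichloro-5-methoxy-1,4-benzoquinone
Product: 18 6-(3,5-dimethoxyphenoxy)-2,7,9-trimethoxydibenzo[b,e][1,4]dioxine-1,4-dione, via monoaryloxy chloroquinone 17 (not isolated)
Conditions: K2CO3 (2.2 equiv), degassed MeCN, −20 °C to rt, argon; 11 added slowly to 16 (1.1 equiv)
Reagents that add atoms: none
Why: The mono‑phenoxide of 11 forms at the hydroxyl beside the aryloxy carbon (it has no para oxygen donor) and adds to C2 of 16, the chloro carbon beta to the C4 carbonyl, which is the carbonyl not weakened by the MeO–C5=C6–C1=O vinylogous ester; chloride then leaves to give 17 (vinylic addition–elimination). The second phenoxide attacks the neighbouring C3 and expels the second chloride, so both dioxin O–C(ring C) bonds are made and ring C arrives as the methoxyquinone. The closest known reaction type is the condensation of catechols with 2,3‑dichloro‑1,4‑naphthoquinone or chloranil to dioxin‑fused quinones. The one ring formed is the 1,4‑dioxin, closed 6‑endo‑trig, and no stereocentre arises. The step needs orientational selectivity (which oxygen on which chloro carbon), secured by matching the more acidic hydroxyl with the more electrophilic chloro carbon, because once the first ether bond exists the closure can go only one way. It also needs substitution to outrun hydrogen and electron exchange between catechol and quinone, for which weak base, degassed solvent, low temperature and slow addition are used, the redox exchange being reversible and chloride loss not.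

Step 11
Reactants: 7 2-(3,5-dimethoxyphenoxy)-3,5-dimethoxyphenol
Product: 19 2-(3,5-dimethoxyphenoxy)-1,5-dimethoxy-3-(methoxymethoxy)benzene
Conditions: MOMCl, i-Pr2NEt, CH2Cl2, 0 °C to rt
Reagents that add atoms: chloromethyl methyl ether, COCCl
Why: acetal (MOM ether) formation at the only hydroxyl; the group protects the future furan oxygen and directs the metalation of step 12.

Step 12
Reactants: 19 2-(3,5-dimethoxyphenoxy)-1,5-dimethoxy-3-(methoxymethoxy)benzene; 18 6-(3,5-dimethoxyphenoxy)-2,7,9-trimethoxydibenzo[b,e][1,4]dioxine-1,4-dione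
Product: 21 racemic 1-[3-(3,5-dimethoxyphenoxy)-4,6-dimethoxy-2-(methoxymethoxy)phenyl]-6-(3,5-dimethoxyphenoxy)-1-hydroxy-2,7,9-trimethoxydibenzo[b,e][1,4]dioxin-4(1H)-one (quinol), via aryllithium 20 (not isolated)
Conditions: 19 (1.3 equiv), n-BuLi, THF, 0 °C, 1 h; then 18, THF, −78 °C; AcOH quench at −78 °C
Reagents that add atoms: none
Why: directed ortho‑metalation at the carbon flanked by OMOM and OMe, then 1,2‑addition of the aryllithium to C1=O of 18, the carbonyl that is chelation‑assisted by the adjacent methoxy group and conjugated to one donor oxygen instead of two; the carbinol centre forms racemic and is removed in step 14.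

Step 13
Reactants: 21 racemic quinol
Product: 23 racemic furan-closed hydroxy-dienone (ring C as cyclohexadienone; tertiary OH on the ring C carbon that carries ring D; ring D oxygen bonded to the former methoxy carbon), via free phenol 22 (not isolated)
Conditions: aq. HCl (3 M), THF, rt to 40 °C
Reagents that add atoms: none
Why: acetal hydrolysis frees the ring D phenol, which adds 5‑exo‑trig to the protonated 3‑methoxy‑dienone and expels methanol (intramolecular vinylogous transesterification), closing the furan; the stereocentre stays racemic.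

Step 14
Reactants: 23 racemic furan-closed hydroxy-dienone
Product: 24 octa-O-methylphlorofucofuroeckol A with the ring C hydroxyl free
Conditions: Zn dust, AcOH/THF, rt
Reagents that add atoms: none
Why: zinc reduction of a 4‑hydroxycyclohexa‑2,5‑dienone (para‑quinol) with loss of the tertiary hydroxyl, a reductive aromatisation that gives the dibenzofuran phenol and removes the only stereocentre.

Step 15
Reactants: 24 octa-O-methylphlorofucofuroeckol A with the ring C hydroxyl free
Product: 25 phlorofucofuroeckol A
Conditions: BBr3 (excess), CH2Cl2, −78 °C to rt; then H2O, argon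
Reagents that add atoms: none
Why: Lewis‑acid cleavage of the eight aryl methyl ethers through aryloxyboron bromides; diaryl ether, dioxin and furan C–O bonds are not cleaved and hydrolysis releases the nonaphenol.

**Compound list**

1 | 2-hydroxy-4,6-dimethoxybenzaldehyde | COc1cc(O)c(C=O)c(OC)c1 | starting material
2 | 2-(benzyloxy)-4,6-dimethoxybenzaldehyde | COc1cc(OCc2ccccc2)c(C=O)c(OC)c1 | intermediate
3 | 2-(benzyloxy)-4,6-dimethoxyphenyl formate | COc1cc(OCc2ccccc2)c(OC=O)c(OC)c1 | intermediate
4 | 2-(benzyloxy)-4,6-dimethoxyphenol | COc1cc(OCc2ccccc2)c(O)c(OC)c1 | intermediate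
5 | 1-iodo-3,5-dimethoxybenzene | COc1cc(I)cc(OC)c1 | starting material
6 | 1-(benzyloxy)-2-(3,5-dimethoxyphenoxy)-3,5-dimethoxybenzene | COc1cc(OC)cc(Oc2c(OC)cc(OC)cc2OCc2ccccc2)c1 | intermediate
7 | 2-(3,5-dimethoxyphenoxy)-3,5-dimethoxyphenol | COc1cc(OC)cc(Oc2c(O)cc(OC)cc2OC)c1 | intermediate
8 | 2-(3,5-dimethoxyphenoxy)-6-(hydroxymethyl)-3,5-dimethoxyphenol | COc1cc(OC)cc(Oc2c(O)c(CO)c(OC)cc2OC)c1 | intermediate
9 | 3-(3,5-dimethoxyphenoxy)-2-hydroxy-4,6-dimethoxybenzaldehyde | COc1cc(OC)cc(Oc2c(O)c(C=O)c(OC)cc2OC)c1 | intermediate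
10 | 3-(3,5-dimethoxyphenoxy)-2-hydroxy-4,6-dimethoxyphenyl formate | COc1cc(OC)cc(Oc2c(O)c(OC=O)c(OC)cc2OC)c1 | intermediate
11 | 3-(3,5-dimethoxyphenoxy)-4,6-dimethoxybenzene-1,2-diol | COc1cc(OC)cc(Oc2c(O)c(O)c(OC)cc2OC)c1 | intermediate
12 | 5-chlorovanillin (3-chloro-4-hydroxy-5-methoxybenzaldehyde) | COc1cc(C=O)cc(Cl)c1O | starting material
13 | 5,6-dichlorovanillin (2,3-dichloro-4-hydroxy-5-methoxybenzaldehyde) | COc1cc(C=O)c(Cl)c(Cl)c1O | intermediate
14 | 2,3-dichloro-4-hydroxy-5-methoxyphenyl formate | COc1cc(OC=O)c(Cl)c(Cl)c1O | intermediate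
15 | 2,3-dichloro-5-methoxybenzene-1,4-diol | COc1cc(O)c(Cl)c(Cl)c1O | intermediate
16 | 2,3-dichloro-5-methoxy-1,4-benzoquinone | COC1=CC(=O)C(Cl)=C(Cl)C1=O | intermediate
17 | 3-chloro-2-[2-(3,5-dimethoxyphenoxy)-6-hydroxy-3,5-dimethoxyphenoxy]-5-methoxy-1,4-benzoquinone | COC1=CC(=O)C(Oc2c(O)c(OC)cc(OC)c2Oc2cc(OC)cc(OC)c2)=C(Cl)C1=O | intermediate
18 | 6-(3,5-dimethoxyphenoxy)-2,7,9-trimethoxydibenzo[b,e][1,4]dioxine-1,4-dione | COC1=CC(=O)C2=C(C1=O)Oc1c(OC)cc(OC)c(Oc3cc(OC)cc(OC)c3)c1O2 | intermediate
19 | 2-(3,5-dimethoxyphenoxy)-1,5-dimethoxy-3-(methoxymethoxy)benzene | COCOc1cc(OC)cc(OC)c1Oc1cc(OC)cc(OC)c1 | intermediate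
20 | [3-(3,5-dimethoxyphenoxy)-4,6-dimethoxy-2-(methoxymethoxy)phenyl]lithium | [Li]c1c(OC)cc(OC)c(Oc2cc(OC)cc(OC)c2)c1OCOC | intermediate
21 | racemic 1-[3-(3,5-dimethoxyphenoxy)-4,6-dimethoxy-2-(methoxymethoxy)phenyl]-6-(3,5-dimethoxyphenoxy)-1-hydroxy-2,7,9-trimethoxydibenzo[b,e][1,4]dioxin-4(1H)-one | COCOc1c(Oc2cc(OC)cc(OC)c2)c(OC)cc(OC)c1C1(O)C(OC)=CC(=O)C2=C1Oc1c(OC)cc(OC)c(Oc3cc(OC)cc(OC)c3)c1O2 | intermediate
22 | racemic 1-[3-(3,5-dimethoxyphenoxy)-2-hydroxy-4,6-dimethoxyphenyl]-6-(3,5-dimethoxyphenoxy)-1-hydroxy-2,7,9-trimethoxydibenzo[b,e][1,4]dioxin-4(1H)-one | Oc1c(Oc2cc(OC)cc(OC)c2)c(OC)cc(OC)c1C1(O)C(OC)=CC(=O)C2=C1Oc1c(OC)cc(OC)c(Oc3cc(OC)cc(OC)c3)c1O2 | intermediate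
23 | racemic furan-closed hydroxy-dienone (ring C a cyclohexadienone with C=O at the future phenol carbon; tertiary OH on the ring C carbon bonded to ring D; all eight methyl ethers kept) | O=C1C=C2Oc3c(Oc4cc(OC)cc(OC)c4)c(OC)cc(OC)c3C2(O)C2=C1Oc1c(Oc3cc(OC)cc(OC)c3)c(OC)cc(OC)c1O2 | intermediate
24 | octa-O-methylphlorofucofuroeckol A, ring C hydroxyl free | Oc1cc2oc3c(Oc4cc(OC)cc(OC)c4)c(OC)cc(OC)c3c2c2c1Oc1c(Oc3cc(OC)cc(OC)c3)c(OC)cc(OC)c1O2 | intermediate
25 | phlorofucofuroeckol A | Oc1cc(O)cc(Oc2c(O)cc(O)c3c2Oc2c(O)cc4oc5c(Oc6cc(O)cc(O)c6)c(O)cc(O)c5c4c2O3)c1 | target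

**Step count and risks**

Total: 15 steps. Longest linear sequence: 11 steps (1, 2, 3, 4, 5, 6, 10, 12, 13, 14, 15).

Steps most likely to fail:

1. Step 10. Hydrogen and electron exchange between the very electron‑rich catechol and the quinone may outrun substitution, and the first ether bond may form with the wrong pairing of oxygen and chloro carbon, since the acidity difference between the two hydroxyls is small. The fallback builds the two C–O bonds one at a time, so that no free catechol meets the quinone and the oxygen that reacts first is fixed. It sets out from aldehyde 9 (only the hydroxyl beside the aryloxy carbon is free) and quinone 16. With K2CO3 in MeCN the phenoxide of 9 displaces the C2 chloride to give 3-chloro-2-[2-(3,5-dimethoxyphenoxy)-6-formyl-3,5-dimethoxyphenoxy]-5-methoxy-1,4-benzoquinone F1. Baeyer–Villiger oxidation with mCPBA in CH2Cl2 turns the formyl group into the formate, 3-chloro-2-[2-(3,5-dimethoxyphenoxy)-6-(formyloxy)-3,5-dimethoxyphenoxy]-5-methoxy-1,4-benzoquinone F2. KHCO3 in MeOH removes the formyl group to give 17, which closes under the same conditions, and the route is rejoined at 18. Which chloro carbon reacts first still rests on the quinone electronics.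

2. Step 12. Metalation may occur at a ring position between two methoxy groups (on ring D or ring E) instead of beside the MOM ether, and the aryllithium may transfer an electron or add in conjugate fashion instead of adding to the carbonyl. The fallback makes the aryllithium by halogen–lithium exchange from a bromide whose position is set before the diaryl ether is built. It sets out from 1. NBS in CH2Cl2 brominates ortho to the chelated hydroxyl to give 3-bromo-2-hydroxy-4,6-dimethoxybenzaldehyde F3. MOMCl and i-Pr2NEt give 3-bromo-4,6-dimethoxy-2-(methoxymethoxy)benzaldehyde F4. mCPBA gives 3-bromo-4,6-dimethoxy-2-(methoxymethoxy)phenyl formate F5, which K2CO3 (cat.) in MeOH converts into 3-bromo-4,6-dimethoxy-2-(methoxymethoxy)phenol F6. Chan–Lam coupling with commercial 3,5-dimethoxyphenylboronic acid (Cu(OAc)2 (cat.), pyridine, O2, 4 Å MS, CH2Cl2, rt) leaves the bromide intact and gives 2-bromo-4-(3,5-dimethoxyphenoxy)-1,5-dimethoxy-3-(methoxymethoxy)benzene F7. n-BuLi in THF at −78 °C then gives aryllithium 20 free of excess base, and the route is rejoined at 20, which is added to 18 as in step 12.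

3. Step 13. Under acid the electron‑rich ring D may be lost from the tertiary carbinol by ipso protonation (retro‑addition), or the dienone may rearrange before the furan closes. The fallback unmasks the phenol with fluoride so that the ring closure runs under basic conditions. It sets out from 7. SEMCl and i-Pr2NEt give 2-(3,5-dimethoxyphenoxy)-1,5-dimethoxy-3-{[2-(trimethylsilyl)ethoxy]methoxy}benzene F8. n-BuLi in THF at 0 °C (the SEM ether directs as the MOM ether does) gives [3-(3,5-dimethoxyphenoxy)-4,6-dimethoxy-2-{[2-(trimethylsilyl)ethoxy]methoxy}phenyl]lithium F9, and addition to 18 at −78 °C with AcOH quench gives the SEM analogue of quinol 21, F10. Bu4NF in THF/DMPU at 45 °C fragments the SEM group; the phenoxide of 22 so formed displaces the methoxy group and, after AcOH quench, the route is rejoined at 23.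

**Further compounds**

F1 | step 10 | 3-chloro-2-[2-(3,5-dimethoxyphenoxy)-6-formyl-3,5-dimethoxyphenoxy]-5-methoxy-1,4-benzoquinone | COC1=CC(=O)C(Oc2c(C=O)c(OC)cc(OC)c2Oc2cc(OC)cc(OC)c2)=C(Cl)C1=O
F2 | step 10 | 3-chloro-2-[2-(3,5-dimethoxyphenoxy)-6-(formyloxy)-3,5-dimethoxyphenoxy]-5-methoxy-1,4-benzoquinone | COC1=CC(=O)C(Oc2c(OC=O)c(OC)cc(OC)c2Oc2cc(OC)cc(OC)c2)=C(Cl)C1=O
F3 | step 12 | 3-bromo-2-hydroxy-4,6-dimethoxybenzaldehyde | COc1cc(OC)c(Br)c(O)c1C=O
F4 | step 12 | 3-bromo-4,6-dimethoxy-2-(methoxymethoxy)benzaldehyde | COCOc1c(Br)c(OC)cc(OC)c1C=O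
F5 | step 12 | 3-bromo-4,6-dimethoxy-2-(methoxymethoxy)phenyl formate | COCOc1c(Br)c(OC)cc(OC)c1OC=O
F6 | step 12 | 3-bromo-4,6-dimethoxy-2-(methoxymethoxy)phenol | COCOc1c(Br)c(OC)cc(OC)c1O
F7 | step 12 | 2-bromo-4-(3,5-dimethoxyphenoxy)-1,5-dimethoxy-3-(methoxymethoxy)benzene | COCOc1c(Br)c(OC)cc(OC)c1Oc1cc(OC)cc(OC)c1
F8 | step 13 | 2-(3,5-dimethoxyphenoxy)-1,5-dimethoxy-3-{[2-(trimethylsilyl)ethoxy]methoxy}benzene | C[Si](C)(C)CCOCOc1cc(OC)cc(OC)c1Oc1cc(OC)cc(OC)c1
F9 | step 13 | [3-(3,5-dimethoxyphenoxy)-4,6-dimethoxy-2-{[2-(trimethylsilyl)ethoxy]methoxy}phenyl]lithium | C[Si](C)(C)CCOCOc1c([Li])c(OC)cc(OC)c1Oc1cc(OC)cc(OC)c1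
F10 | step 13 | racemic SEM analogue of quinol 21 | C[Si](C)(C)CCOCOc1c(Oc2cc(OC)cc(OC)c2)c(OC)cc(OC)c1C1(O)C(OC)=CC(=O)C2=C1Oc1c(OC)cc(OC)c(Oc3cc(OC)cc(OC)c3)c1O2
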